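**Plan** (target numbered as a 2-oxaspiro[4.5]deca-6,9-dien-8-one: C1 carries the aryloxy side chain (C1′), O2, C3 the aryl group, C4 the CH2OH group, C5 is spiro, C7 carries OMe, C8 is C=O)
- Retrosynthesis: remove the C9=C10 unsaturation and the silyl groups; open the oxolane at the benzylic C3–O2 bond; cut C1–C1′ (syn glycolate aldol on a C1 aldehyde); cut C5–C6 and C9–C10 together (Diels–Alder of an α-methylene lactone with a 1-amino-2-methoxy-3-silyloxydiene); cut C3–C4 (syn aldol).
- Forward order: temporary γ-lactone (C1 as the carbonyl, ring oxygen = the oxygen of the C4 CH2OH group), then the spiro carbocycle by [4+2], lactone opened to the C1 aldehyde, side chain joined, oxolane closed through O2–C3, second ring double bond last.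
- Enabling feature: C1, the oxolane carbon next to spiro C5, can be raised to a carbonyl that activates an exocyclic C5=C10 methylene, and C6–C7(OMe)–C8(=O)–C9 is the footprint of the diene. In the oxolane the C6 arm is cis to the substituents on both C1 and C4, but in the lactone closed through the CH2O oxygen it is trans to the single neighbouring substituent, so the cycloaddition is sterically matched.
- Stereochemistry: C4 (and C3) from an Evans syn aldol with the (S)-auxiliary; C5 from the cycloaddition anti to the C4 substituent; C1 and C1′ from a second Evans syn aldol with the (R)-auxiliary; C3 confirmed trans to C4 in the acid-mediated ring closure.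

Key step: step 10

Remark: the dimethylamino-bearing ring carbon of 17–20, 24, 25 and F2–F4 is expected mainly as one epimer (endo adduct), is drawn without configuration and is destroyed in step 16; lactol 9 is an anomer mixture.
Abbreviations: ArT = 3-methoxy-4-(triisopropylsilyloxy)phenyl; TBS = tert-butyldimethylsilyl; TIPS = triisopropylsilyl; TMS = trimethylsilyl.

Step 1
Reactants: 1 vanillin
Product: 2 3-methoxy-4-(triisopropylsilyloxy)benzaldehyde
Conditions: iPr3SiCl, imidazole, DMF, rt
Reagents that add atoms: chlorotri(propan-2-yl)silane, CC(C)[Si](Cl)(C(C)C)C(C)C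
Why: Standard silylation of a phenol; the bulky aryl silyl ether should survive borohydride, amide bases, the Grignard reagent and dilute acid and falls to fluoride in the last step.

Step 2
Reactants: 3 (S)-4-benzyloxazolidin-2-one; 4 pent-4-enoyl chloride
Product: 5 (S)-4-benzyl-3-(pent-4-enoyl)oxazolidin-2-one
Conditions: n-BuLi, THF, −78 °C; then 4, −78 → 0 °C
Reagents that add atoms: none
Why: N-acylation of the lithiated oxazolidinone with an acid chloride (standard imide formation); no stereocentre is touched.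

Step 3
Reactants: 5 (S)-4-benzyl-3-(pent-4-enoyl)oxazolidin-2-one; 2 3-methoxy-4-(triisopropylsilyloxy)benzaldehyde
Product: 6 (4S)-4-benzyl-3-[(2S)-2-[(S)-hydroxy(ArT)methyl]pent-4-enoyl]oxazolidin-2-one
Conditions: Bu2BOTf, Et3N, CH2Cl2, −78 → 0 °C; then 2, −78 → 0 °C; pH 7 buffer (NaH2PO4/Na2HPO4), MeOH, H2O2, 0 °C
Reagents that add atoms: none
Why: Evans syn aldol reaction: the Z boron enolate reacts through a closed chair transition state on the face away from the benzyl group of the (S)-auxiliary, which sets the future C4 (2S in 6) and the carbinol carbon (S, syn).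

Step 4
Reactants: 6 syn-aldol adduct
Product: 7 (4S)-4-benzyl-3-[(2S)-2-[(S)-methoxy(ArT)methyl]pent-4-enoyl]oxazolidin-2-one
Conditions: Me3OBF4, 1,8-bis(dimethylamino)naphthalene, CH2Cl2, 0 °C → rt
Reagents that add atoms: trimethyloxonium tetrafluoroborate, C[O+](C)C.F[B-](F)(F)F
Why: O-methylation with an oxonium salt and a non-nucleophilic base avoids retro-aldol and epimerisation; the benzylic methyl ether cannot migrate, resists base and hydride, and is meant to ionise only in step 16.

Step 5
Reactants: 7 methyl ether imide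
Product: 8 (2R)-2-[(S)-methoxy(ArT)methyl]pent-4-en-1-ol
Conditions: NaBH4, THF/H2O (4:1), 0 °C → rt
Reagents that add atoms: none
Why: Borohydride reductive cleavage of the N-acyl oxazolidinone at the exocyclic carbonyl gives the primary alcohol and returns the auxiliary; neither stereocentre can epimerise under these conditions.

Step 6
Reactants: 8 alkenol
Product: 10 (4R)-4-[(S)-methoxy(ArT)methyl]oxolan-2-one, via lactol 9 (not isolated)
Conditions: O3, CH2Cl2, −78 °C; Me2S, −78 °C → rt; then TEMPO (cat.), PhI(OAc)2, CH2Cl2, rt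
Reagents that add atoms: ozone, [O-][O+]=O
Why: Ozonolysis of the terminal alkene (much faster than attack on the arene) gives an aldehyde that closes onto the primary hydroxyl to the lactol, and oxoammonium (TEMPO) oxidation gives the γ-lactone whose ring oxygen is the C4–CH2 oxygen; no stereocentre is affected.

Step 7
Reactants: 10 lactone
Product: 13 (4R)-4-[(S)-methoxy(ArT)methyl]-3-methylideneoxolan-2-one, via Mannich base 11 (not isolated), via ammonium iodide 12 (not isolated)
Conditions: LiN(iPr)2, THF, −78 °C; CH2=NMe2+ I−, −78 °C → rt; then MeI, MeOH, rt; then NaHCO3 (aq), CH2Cl2, rt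
Reagents that add atoms: N,N-dimethylmethyleneiminium iodide, C=[N+](C)C.[I-]
Why: Mannich aminomethylation of the lactone enolate followed by N-methylation and E1cB elimination is the standard α-methylenation of γ-butyrolactones; the transient α-stereocentre is destroyed and C4 is not enolisable.

Step 8
Reactants: 14 methoxyacetone
Product: 15 (Z)-4-(dimethylamino)-3-methoxybut-3-en-2-one
Conditions: Me2NCH(OMe)2, neat, 100 °C
Reagents that add atoms: N,N-dimethylformamide dimethyl acetal, COC(OC)N(C)C
Why: Enaminone formation by condensation of the amide acetal at the more acidic, methoxy-bearing methylene of the ketone; the amino group ends trans to the acetyl group.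

Step 9
Reactants: 15 enaminone
Product: 16 (1Z)-3-(tert-butyldimethylsilyloxy)-2-methoxy-N,N-dimethylbuta-1,3-dien-1-amine
Conditions: KN(SiMe3)2, THF, −78 °C; tBuMe2SiCl, −78 → 0 °C
Reagents that add atoms: tert-butyl(chloro)dimethylsilane, CC(C)(C)[Si](C)(C)Cl
Why: Kinetic deprotonation of the methyl ketone of the vinylogous amide and O-silylation is the standard preparation of 1-amino-3-silyloxybuta-1,3-dienes.

Step 10
Reactants: 13 α-methylene lactone; 16 aminosilyloxy diene
Product: 17 (4R,5S)-8-(tert-butyldimethylsilyloxy)-6-(dimethylamino)-7-methoxy-4-[(S)-methoxy(ArT)methyl]-2-oxaspiro[4.5]dec-7-en-1-one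
Conditions: toluene, 70 °C (sealed); concentration, no acidic work-up
Reagents that add atoms: none
Why: Normal-electron-demand Diels–Alder reaction, concerted but asynchronous: the silyl enol ether CH2 terminus of 16 bonds to the exocyclic methylene carbon of 13 (β to the lactone carbonyl, future C10) and the amino-bearing terminus to the lactone α-carbon (future C5), so that the diene carbon carrying OMe becomes C7 and the silyloxy carbon C8. The closest known reaction type is the cycloaddition of 1-amino-3-silyloxybuta-1,3-dienes with α-substituted acrylic esters, acroleins and α-methylene lactones, which is used to build the quaternary carbon of 4,4-disubstituted cyclohexenones. The six-membered carbocycle is closed by an intermolecular [4+2] cycloaddition, suprafacial on both partners, and is spiro-fused to the lactone because the dienophile is exocyclic to that ring. The only stereocentre that survives, quaternary C5, is controlled by the resident C4 centre of the lactone: the diene should add to the face of the exocyclic alkene opposite the methoxy(aryl)methyl group on the neighbouring ring carbon, which puts the amino-bearing carbon (future C6) trans to that group, the arrangement that becomes cis to both neighbours once the ring oxygen is moved from the CH2 group to C3; the configuration of the amino-bearing carbon itself (endo or exo) is lost in step 16. The step needs regioselectivity, secured by the matched polarisation of the amino/silyloxy diene and the unsaturated lactone, and facial selectivity, secured by having a single substituent next to the reacting carbon in the temporary lactone; the silyl enol ether of the adduct is kept as a mask for the C8 ketone through steps 11 to 15.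

Step 11
Reactants: 17 spiro cycloadduct
Product: 19 (1S)-4-(TBS-oxy)-1-[(2R,3S)-1-(TBS-oxy)-3-methoxy-3-(ArT)propan-2-yl]-2-(dimethylamino)-N,3-dimethoxy-N-methylcyclohex-3-ene-1-carboxamide, via hydroxy amide 18 (not isolated)
Conditions: MeNHOMe·HCl, iPrMgCl, THF, −20 → 0 °C; NaHCO3 (aq) work-up; then tBuMe2SiCl, imidazole, DMF, rt
Reagents that add atoms: N,O-dimethylhydroxylamine hydrochloride, CNOC.Cl; tert-butyl(chloro)dimethylsilane, CC(C)(C)[Si](C)(C)Cl
Why: Magnesium amide aminolysis of a lactone to the N-methoxy-N-methylamide is a known, purely basic ring opening that the aminated silyl enol ether should survive; immediate silylation of the freed primary alcohol prevents relactonisation.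

Step 12
Reactants: 19 N-methoxy-N-methylamide
Product: 20 (1S)-4-(TBS-oxy)-1-[(2R,3S)-1-(TBS-oxy)-3-methoxy-3-(ArT)propan-2-yl]-2-(dimethylamino)-3-methoxycyclohex-3-ene-1-carbaldehyde
Conditions: iBu2AlH, THF, −78 °C; KNaC4H4O6 (aq)
Reagents that add atoms: none
Why: Hydride reduction of an N-methoxy-N-methylamide stops at the chelated tetrahedral intermediate and releases the aldehyde on work-up; the aldehyde has no α-hydrogen, so the quaternary centre cannot epimerise.

Step 13
Reactants: 21 methyl 3-(4-hydroxy-3-methoxyphenyl)propanoate; 22 (R)-4-benzyl-3-(chloroacetyl)oxazolidin-2-one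
Product: 23 (R)-4-benzyl-3-{2-[2-methoxy-4-(3-methoxy-3-oxopropyl)phenoxy]acetyl}oxazolidin-2-one
Conditions: K2CO3, NaI (cat.), acetone, rt
Reagents that add atoms: none
Why: Williamson O-alkylation of the phenoxide with an α-chloro imide (SN2, iodide catalysis) under mild carbonate conditions; the auxiliary stereocentre is untouched.

Step 14
Reactants: 20 aldehyde; 23 aryloxyacetyl imide
Product: 24 (4R)-4-benzyl-3-[(2R,3S)-3-hydroxy-2-aryloxy-3-(cyclohexenyl)propanoyl]oxazolidin-2-one (aryloxy = 2-methoxy-4-(3-methoxy-3-oxopropyl)phenoxy; cyclohexenyl = the 1S ring of 20)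
Conditions: Bu2BOTf, Et3N, CH2Cl2, −78 → 0 °C; then 20, −78 → −20 °C; pH 7 buffer (NaH2PO4/Na2HPO4), MeOH, no peroxide
Reagents that add atoms: none
Why: Evans syn glycolate aldol: the Z boron enolate of the (R)-imide adds to the non-enolisable aldehyde through a closed chair transition state under reagent control, setting C1 (S) and the aryloxy-bearing carbon syn to it (2R in 24, which becomes 1′S after reduction); the base-buffered, peroxide-free protocol is chosen to keep the masked enone intact.

Step 15
Reactants: 24 aldol adduct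
Product: 25 (1S,2S)-2-[4-(3-hydroxypropyl)-2-methoxyphenoxy]-1-(cyclohexenyl)propane-1,3-diol (cyclohexenyl = the 1S ring of 20)
Conditions: LiBH4, MeOH (2 equiv), THF, 0 °C → rt
Reagents that add atoms: none
Why: Lithium borohydride removes the auxiliary reductively to give the primary alcohol and reduces the aryl propanoate ester to the 3-hydroxypropyl group in the same operation, while silyl ethers and the silyl enol ether are inert; no stereocentre is affected.

Step 16
Reactants: 25 triol
Product: 27 (1S,3S,4R,5S)-1-[(1S)-2-hydroxy-1-[4-(3-hydroxypropyl)-2-methoxyphenoxy]ethyl]-4-(hydroxymethyl)-7-methoxy-3-(ArT)-2-oxaspiro[4.5]dec-6-en-8-one, via acyclic enone 26 (not isolated)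
Conditions: HCl (0.3 M) in MeOH/CH2Cl2, 0 → 40 °C; NaHCO3 (aq)
Reagents that add atoms: none
Why: Acid turns the aminated silyl enol ether into the 2-methoxy enone (hydrolysis, β-elimination of dimethylamine), cleaves the primary silyl ether and ionises the benzylic methyl ether to a p-silyloxybenzyl cation that the C1 hydroxyl captures (SN1, five-membered ring, leaving group exocyclic), and the reversible ionisation is expected to settle C3 with the aryl group trans to the C4 hydroxymethyl group, while methanol keeps the enol methyl ether intact by degenerate exchange.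

Step 17
Reactants: 27 spiro enone
Product: 30 CNP0252711.1, via silyl dienol ether 28 (not isolated), via silylated dienone 29 (not isolated)
Conditions: Me3SiOTf, Et3N, CH2Cl2, 0 °C; then Pd(OAc)2, MeCN, rt; then HF·pyridine, pyridine, THF, 0 °C
Reagents that add atoms: none
Why: Enolisation can only occur toward C9, so silylation gives the 2-silyloxy diene (and caps the three hydroxyls), Saegusa–Ito oxidation with palladium diacetate introduces the C9=C10 double bond, and buffered fluoride removes all silyl groups without exposing the spirodienone to strong acid or base; no stereocentre is affected.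

**Compound list**

1 | vanillin (4-hydroxy-3-methoxybenzaldehyde) | O=Cc1ccc(O)c(OC)c1 | starting material
2 | 3-methoxy-4-(triisopropylsilyloxy)benzaldehyde | O=Cc1ccc(O[Si](C(C)C)(C(C)C)C(C)C)c(OC)c1 | intermediate
3 | (S)-4-benzyloxazolidin-2-one | O=C1OC[C@H](Cc2ccccc2)N1 | starting material
4 | pent-4-enoyl chloride | C=CCCC(Cl)=O | starting material
5 | (S)-4-benzyl-3-(pent-4-enoyl)oxazolidin-2-one | C=CCCC(=O)N1[C@@H](Cc2ccccc2)COC1=O | intermediate
6 | (4S)-4-benzyl-3-[(2S)-2-[(S)-hydroxy(ArT)methyl]pent-4-enoyl]oxazolidin-2-one | C=CC[C@H](C(=O)N1[C@@H](Cc2ccccc2)COC1=O)[C@H](O)c1ccc(O[Si](C(C)C)(C(C)C)C(C)C)c(OC)c1 | intermediate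
7 | (4S)-4-benzyl-3-[(2S)-2-[(S)-methoxy(ArT)methyl]pent-4-enoyl]oxazolidin-2-one | C=CC[C@H](C(=O)N1[C@@H](Cc2ccccc2)COC1=O)[C@H](OC)c1ccc(O[Si](C(C)C)(C(C)C)C(C)C)c(OC)c1 | intermediate
8 | (2R)-2-[(S)-methoxy(ArT)methyl]pent-4-en-1-ol | C=CC[C@H](CO)[C@H](OC)c1ccc(O[Si](C(C)C)(C(C)C)C(C)C)c(OC)c1 | intermediate
9 | (4R)-4-[(S)-methoxy(ArT)methyl]oxolan-2-ol (lactol, both anomers) | OC1C[C@H](CO1)[C@H](OC)c1ccc(O[Si](C(C)C)(C(C)C)C(C)C)c(OC)c1 | intermediate (not isolated)
10 | (4R)-4-[(S)-methoxy(ArT)methyl]oxolan-2-one | O=C1C[C@H](CO1)[C@H](OC)c1ccc(O[Si](C(C)C)(C(C)C)C(C)C)c(OC)c1 | intermediate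
11 | (3S,4R)-3-[(dimethylamino)methyl]-4-[(S)-methoxy(ArT)methyl]oxolan-2-one (Mannich base) | CN(C)C[C@@H]1[C@@H]([C@H](OC)c2ccc(O[Si](C(C)C)(C(C)C)C(C)C)c(OC)c2)COC1=O | intermediate (not isolated)
12 | trimethylammonium iodide of 11 | C[N+](C)(C)C[C@@H]1[C@@H]([C@H](OC)c2ccc(O[Si](C(C)C)(C(C)C)C(C)C)c(OC)c2)COC1=O.[I-] | intermediate (not isolated)
13 | (4R)-4-[(S)-methoxy(ArT)methyl]-3-methylideneoxolan-2-one | C=C1[C@H](COC1=O)[C@H](OC)c1ccc(O[Si](C(C)C)(C(C)C)C(C)C)c(OC)c1 | intermediate
14 | methoxyacetone (1-methoxypropan-2-one) | COCC(C)=O | starting material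
15 | (Z)-4-(dimethylamino)-3-methoxybut-3-en-2-one | CC(=O)/C(OC)=C/N(C)C | intermediate
16 | (1Z)-3-(tert-butyldimethylsilyloxy)-2-methoxy-N,N-dimethylbuta-1,3-dien-1-amine | C=C(O[Si](C)(C)C(C)(C)C)/C(OC)=C/N(C)C | intermediate
17 | (4R,5S)-8-(tert-butyldimethylsilyloxy)-6-(dimethylamino)-7-methoxy-4-[(S)-methoxy(ArT)methyl]-2-oxaspiro[4.5]dec-7-en-1-one (C6 epimers) | CN(C)C1C(OC)=C(O[Si](C)(C)C(C)(C)C)CC[C@@]12C(=O)OC[C@@H]2[C@H](OC)c1ccc(O[Si](C(C)C)(C(C)C)C(C)C)c(OC)c1 | intermediate
18 | (1S)-4-(TBS-oxy)-2-(dimethylamino)-1-[(2R,3S)-1-hydroxy-3-methoxy-3-(ArT)propan-2-yl]-N,3-dimethoxy-N-methylcyclohex-3-ene-1-carboxamide | CN(C)C1C(OC)=C(O[Si](C)(C)C(C)(C)C)CC[C@]1(C(=O)N(C)OC)[C@H](CO)[C@H](OC)c1ccc(O[Si](C(C)C)(C(C)C)C(C)C)c(OC)c1 | intermediate (not isolated)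
19 | (1S)-4-(TBS-oxy)-1-[(2R,3S)-1-(TBS-oxy)-3-methoxy-3-(ArT)propan-2-yl]-2-(dimethylamino)-N,3-dimethoxy-N-methylcyclohex-3-ene-1-carboxamide | CN(C)C1C(OC)=C(O[Si](C)(C)C(C)(C)C)CC[C@]1(C(=O)N(C)OC)[C@H](CO[Si](C)(C)C(C)(C)C)[C@H](OC)c1ccc(O[Si](C(C)C)(C(C)C)C(C)C)c(OC)c1 | intermediate
20 | (1S)-4-(TBS-oxy)-1-[(2R,3S)-1-(TBS-oxy)-3-methoxy-3-(ArT)propan-2-yl]-2-(dimethylamino)-3-methoxycyclohex-3-ene-1-carbaldehyde | CN(C)C1C(OC)=C(O[Si](C)(C)C(C)(C)C)CC[C@]1(C=O)[C@H](CO[Si](C)(C)C(C)(C)C)[C@H](OC)c1ccc(O[Si](C(C)C)(C(C)C)C(C)C)c(OC)c1 | intermediate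
21 | methyl 3-(4-hydroxy-3-methoxyphenyl)propanoate | COC(=O)CCc1ccc(O)c(OC)c1 | starting material
22 | (R)-4-benzyl-3-(chloroacetyl)oxazolidin-2-one | O=C(CCl)N1[C@H](Cc2ccccc2)COC1=O | starting material
23 | (R)-4-benzyl-3-{2-[2-methoxy-4-(3-methoxy-3-oxopropyl)phenoxy]acetyl}oxazolidin-2-one | COC(=O)CCc1ccc(OCC(=O)N2[C@H](Cc3ccccc3)COC2=O)c(OC)c1 | intermediate
24 | aldol adduct: (4R)-auxiliary imide of the (2R,3S)-3-hydroxy-2-aryloxypropanoic acid carrying the 1S ring of 20 at C3 | CN(C)C1C(OC)=C(O[Si](C)(C)C(C)(C)C)CC[C@]1([C@H](O)[C@@H](Oc2ccc(CCC(=O)OC)cc2OC)C(=O)N2[C@H](Cc3ccccc3)COC2=O)[C@H](CO[Si](C)(C)C(C)(C)C)[C@H](OC)c1ccc(O[Si](C(C)C)(C(C)C)C(C)C)c(OC)c1 | intermediate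
25 | (1S,2S)-2-[4-(3-hydroxypropyl)-2-methoxyphenoxy]-1-(ring of 20)propane-1,3-diol | CN(C)C1C(OC)=C(O[Si](C)(C)C(C)(C)C)CC[C@]1([C@H](O)[C@H](CO)Oc2ccc(CCCO)cc2OC)[C@H](CO[Si](C)(C)C(C)(C)C)[C@H](OC)c1ccc(O[Si](C(C)C)(C(C)C)C(C)C)c(OC)c1 | intermediate
26 | acyclic 2-methoxycyclohex-2-enone tetrol with benzylic OMe (unmasked, primary silyl ether cleaved, ring not yet closed) | COC1=C[C@@](CCC1=O)([C@H](O)[C@H](CO)Oc1ccc(CCCO)cc1OC)[C@H](CO)[C@H](OC)c1ccc(O[Si](C(C)C)(C(C)C)C(C)C)c(OC)c1 | intermediate (not isolated)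
27 | (1S,3S,4R,5S)-1-[(1S)-2-hydroxy-1-[4-(3-hydroxypropyl)-2-methoxyphenoxy]ethyl]-4-(hydroxymethyl)-7-methoxy-3-(ArT)-2-oxaspiro[4.5]dec-6-en-8-one | COC1=C[C@]2(CCC1=O)[C@H](CO)[C@@H](c1ccc(O[Si](C(C)C)(C(C)C)C(C)C)c(OC)c1)O[C@@H]2[C@H](CO)Oc1ccc(CCCO)cc1OC | intermediate
28 | tris(O-TMS) 8-(trimethylsilyloxy)-6,8-diene of 27 | COC1=C[C@]2(CC=C1O[Si](C)(C)C)[C@H](CO[Si](C)(C)C)[C@@H](c1ccc(O[Si](C(C)C)(C(C)C)C(C)C)c(OC)c1)O[C@@H]2[C@H](CO[Si](C)(C)C)Oc1ccc(CCCO[Si](C)(C)C)cc1OC | intermediate (not isolated)
29 | tris(O-TMS) O-TIPS ether of the target dienone | COC1=C[C@]2(C=CC1=O)[C@H](CO[Si](C)(C)C)[C@@H](c1ccc(O[Si](C(C)C)(C(C)C)C(C)C)c(OC)c1)O[C@@H]2[C@H](CO[Si](C)(C)C)Oc1ccc(CCCO[Si](C)(C)C)cc1OC | intermediate (not isolated)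
30 | CNP0252711.1, (1S,3S,4R,5S)-1-[(1S)-2-hydroxy-1-[4-(3-hydroxypropyl)-2-methoxyphenoxy]ethyl]-3-(4-hydroxy-3-methoxyphenyl)-4-(hydroxymethyl)-7-methoxy-2-oxaspiro[4.5]deca-6,9-dien-8-one | COC1=C[C@]2(C=CC1=O)[C@H](CO)[C@@H](c1ccc(O)c(OC)c1)O[C@@H]2[C@H](CO)Oc1ccc(CCCO)cc1OC | target

**Totals**

Total step count: 17. Longest linear sequence: 13 steps (steps 1, 3–7, 10–12, 14–17, from vanillin).

**Steps most likely to fail**

Step 14. The boron enolate may not add to the neopentyl aldehyde, which is flanked on both sides by substituted carbons. Alternatively the aminated silyl enol ether may be unmasked early by the ammonium triflate or the boron Lewis acid, so that the freed enone would be reduced in step 15. Fallback, setting out from 20 and 21 and returning at 25: phenol 21 would be O-alkylated with tert-butyl bromoacetate (K2CO3, acetone) to tert-butyl [2-methoxy-4-(3-methoxy-3-oxopropyl)phenoxy]acetate F1. Its lithium enolate (LiN(iPr)2, THF, −78 °C), small and used in a purely basic medium, would add to 20 to give the β-hydroxy tert-butyl ester F2, and the syn isomer with the configuration of 24 would be separated by chromatography. LiAlH4 (THF, 0 °C) would then reduce both ester groups to give 25.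

Step 11. Aminolysis of the lactone carbonyl next to the quaternary carbon may be too slow, or the ring-opened hydroxy amide may relactonise before it is silylated. Fallback, setting out from 17 and returning at 20 (steps 11 and 12 replaced): LiAlH4 (THF, 0 °C) would reduce the lactone to the diol F3. The less hindered side-chain CH2OH would be silylated selectively (tBuMe2SiCl, imidazole, CH2Cl2, −20 °C) to the mono-silyl ether F4, leaving the neopentyl alcohol. A Parikh–Doering oxidation (SO3·pyridine, DMSO, iPr2NEt) would convert that alcohol into aldehyde 20.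

Step 10. The 2-methoxy-substituted diene may add too slowly to the hindered exocyclic alkene and decompose on heating, or facial selectivity may erode at the temperature required. Fallback, setting out from 13 and 15 and returning at 17: an anionic double Michael annulation at low temperature. The potassium dienolate of 15 (KN(SiMe3)2, THF, −78 °C) would add to the methylene carbon of 13, the lactone enolate so formed would close onto the aminovinyl ketone carbon, and tBuMe2SiCl would trap the resulting enolate as 17. The same two bonds would form stepwise with the same anti approach and without any new compound (F0).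

Further compounds
F1 | step 14 | tert-butyl [2-methoxy-4-(3-methoxy-3-oxopropyl)phenoxy]acetate | COC(=O)CCc1ccc(OCC(=O)OC(C)(C)C)c(OC)c1
F2 | step 14 | tert-butyl (2R,3S)-3-hydroxy-2-[2-methoxy-4-(3-methoxy-3-oxopropyl)phenoxy]-3-(1S ring of 20)propanoate | CN(C)C1C(OC)=C(O[Si](C)(C)C(C)(C)C)CC[C@]1([C@H](O)[C@@H](Oc2ccc(CCC(=O)OC)cc2OC)C(=O)OC(C)(C)C)[C@H](CO[Si](C)(C)C(C)(C)C)[C@H](OC)c1ccc(O[Si](C(C)C)(C(C)C)C(C)C)c(OC)c1
F3 | step 11 | diol: (1S)-1-(hydroxymethyl) ring with (2R,3S)-1-hydroxy-3-methoxy-3-(ArT)propan-2-yl side chain | CN(C)C1C(OC)=C(O[Si](C)(C)C(C)(C)C)CC[C@]1(CO)[C@H](CO)[C@H](OC)c1ccc(O[Si](C(C)C)(C(C)C)C(C)C)c(OC)c1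
F4 | step 11 | mono-silyl ether of F3 (side-chain CH2O-TBS, ring CH2OH free) | CN(C)C1C(OC)=C(O[Si](C)(C)C(C)(C)C)CC[C@]1(CO)[C@H](CO[Si](C)(C)C(C)(C)C)[C@H](OC)c1ccc(O[Si](C(C)C)(C(C)C)C(C)C)c(OC)c1
F0 | step 10 | none | none
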